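The synthesis rests on cutting ring A from ring B at C1–C10 and C4–C5. Ring B carries oxygen at C6 and C9 (para), methyls at C8 and C10, and a cis C5–H/C10–CH3 fusion to ring A. This is the imprint of 2,6-dimethyl-1,4-benzoquinone after a suprafacial [4+2] addition. One catalytic enantioselective Diels–Alder reaction with 4-methylpenta-1,3-diene makes ring A, both bonds, the C4 gem-dimethyl group and the C5/C10 stereocentres from two purchased achiral compounds. C6, C8 and C9 are then relayed from this fusion. C13 is set by reagent control. Rings C and D are closed by epoxide opening and alkynol cycloisomerisation.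

Key step: step 1

Reading of the target (labdane numbering): 5R,6R,8R,9R,10S,13R. H5, C10-CH3, 6-OAc and C11 lie on the β face; 8-CH3 and O9 lie on the α face. On ring C, C16 is cis to C8 and C14 is cis to C10. Adduct 3 as drawn (5R,10S) maps onto this without change.

Assumption: the absolute sense of step 1 is assigned from the usual pre-transition-state picture of quinone–oxazaborolidinium complexes. Both prolinol antipodes are commercial, so the (S)-prolinol would be used if the (5S,10R) adduct were favoured.

Step 1
Reactants: 1 2,6-dimethyl-1,4-benzoquinone; 2 4-methylpenta-1,3-diene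
Product: 3 (5R,10S)-cis-enedione, (4aR,8aS)-2,5,5,8a-tetramethyl-4a,5,8,8a-tetrahydronaphthalene-1,4-dione
Conditions: B-(o-tolyl)oxazaborolidinium triflimide from (R)-α,α-diphenylprolinol, o-tolylboronic acid and Tf2NH (20 mol %), 2 (5 equiv, slow addition), CH2Cl2, −40 to −20 °C
Reagents that add atoms: none
Why: The boron Lewis acid binds the C6 carbonyl oxygen, the only one flanked by vinylic C–H, which puts the largest LUMO coefficient on the β carbon C10, so the nucleophilic CH2 terminus of 2 bonds to C10 slightly ahead of the CMe2 terminus bonding to C5 in a concerted, asynchronous [4+2] cycloaddition. The closest known reaction type is the oxazaborolidinium-catalysed enantioselective Diels–Alder reaction of substituted 1,4-benzoquinones with acyclic dienes. Ring A is closed in the intermolecular [4π+2π] mode, with both σ bonds (C1–C10 and C4–C5) made on the same face of the ring B alkene. H5 and C10-CH3 therefore end cis by suprafacial addition to a cyclic alkene, and the absolute configuration (5R,10S) is fixed by the catalyst, whose aryl group covers one face of the bound C5=C10 bond. Regioselectivity is needed and is secured electronically by carbonyl-selective coordination and sterically because the CMe2 terminus meets the unsubstituted C5, while endo/exo selectivity is irrelevant because neither diene terminus becomes a stereocentre. A second cycloaddition is not expected because the remaining C7=C8 bond of 3 lies in a folded, hindered enedione.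

Step 2
Reactants: 3 (5R,10S)-cis-enedione
Product: 4 (5R,6S,10S)-6α-hydroxy enone (C9 ketone, C7=C8 and C2=C3 retained)
Conditions: NaBH4, CeCl3·7H2O, MeOH, −78 °C
Reagents that add atoms: none
Why: Luche 1,2-reduction, in which the hard hydride takes only the C6 carbonyl because C9 is flanked by quaternary C10 and the C8 methyl, and approaches from the convex β face (that of H5 and C10-CH3), which should set the 6α-alcohol before C5 can epimerise.

Step 3
Reactants: 4 (5R,6S,10S)-6α-hydroxy enone
Product: 5 (5R,6R,10S)-6β-(4-nitrobenzoyloxy) enone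
Conditions: 4-nitrobenzoic acid, PPh3, DIAD, toluene, 0 °C to rt
Reagents that add atoms: 4-nitrobenzoic acid, SMILES OC(=O)c1ccc(cc1)[N+](=O)[O-]
Why: Mitsunobu reaction, in which SN2 displacement of the allylic 6α-oxyphosphonium group by the carboxylate inverts C6 to 6β; the acidic aroic acid is the usual choice for hindered alcohols, and a removable ester is chosen because no ester would survive step 6.

Step 4
Reactants: 5 (5R,6R,10S)-6β-(4-nitrobenzoyloxy) enone
Product: 6 (5R,6R,10S)-6β-hydroxy enone
Conditions: K2CO3 (0.2 equiv), MeOH, 0 °C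
Reagents that add atoms: none
Why: Base-catalysed transesterification of an activated aroate breaks the acyl–oxygen bond, so C6 keeps its configuration, and C5 is no longer α to a carbonyl, so the cis fusion is safe.

Step 5
Reactants: 6 (5R,6R,10S)-6β-hydroxy enone
Product: 7 (5R,6R,8R,10S)-6β-hydroxy-8α-methyl-9-ketone, rings A and B saturated
Conditions: H2 (10 bar), [Ir(cod)(PCy3)(py)]PF6 (5 mol %), CH2Cl2, rt
Reagents that add atoms: none
Why: Hydroxyl-directed homogeneous hydrogenation, in which the cationic iridium centre binds the allylic 6β-OH and delivers H2 to the β face of C7=C8 (8β-H, 8α-CH3, 8R), while the disubstituted C2=C3 bond is saturated in the same operation.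

Step 6
Reactants: 7 (5R,6R,8R,10S)-6β-hydroxy-8α-methyl-9-ketone
Product: 8 (5R,6R,8R,9R,10S)-9β-vinyl-6β,9α-diol
Conditions: vinylMgBr (4 equiv), anhydrous CeCl3 (4 equiv), THF, −78 to 0 °C; aq NH4Cl
Reagents that add atoms: vinylmagnesium bromide, SMILES C=C[Mg]Br
Why: Organocerium 1,2-addition to a hindered enolisable ketone, whose low basicity leaves the kinetic C8 centre untouched; because the α face of C9 is closed by C1 of ring A and by the 8α-methyl, vinyl should enter from the β face and set 9R (9α-OH, C11 β), with one equivalent of reagent masking the 6-OH as its alkoxide.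

Step 7
Reactants: 8 (5R,6R,8R,9R,10S)-9β-vinyl-6β,9α-diol; 9 2-bromoprop-2-en-1-ol
Product: 11 (5R,6R,8R,9R,10S)-triol with the chain C11H2–C12H2–C13(=C16H2)–C14H2OH on C9β, via C12 9-BBN borane 10 (not isolated)
Conditions: 9-BBN (3.5 equiv), THF, rt; then 9, PdCl2(dppf) (5 mol %), AsPh3, Cs2CO3, DMF–H2O, rt
Reagents that add atoms: 9-borabicyclo[3.3.1]nonane, SMILES B1C2CCCC1CCC2 (its boron stays only in 10)
Why: Anti-Markovnikov hydroboration of the only alkene followed by B-alkyl Suzuki–Miyaura coupling with the alkenyl bromide joins C12 to C13 without creating a stereocentre, and free hydroxyls are tolerated when the borane is used in excess.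

Step 8
Reactants: 11 (5R,6R,8R,9R,10S)-triol
Product: 12 (13S)-13,16-epoxy alcohol (6β-OH, 9α-OH and C14H2OH free)
Conditions: Ti(OiPr)4 (20 mol %), L-(+)-diethyl tartrate (24 mol %), t-BuOOH, 4 Å MS, CH2Cl2, −20 °C; NaOH/brine work-up
Reagents that add atoms: tert-butyl hydroperoxide, SMILES CC(C)(C)OO
Why: Sharpless asymmetric epoxidation of a 2-substituted allylic alcohol, the only alkene present, under reagent control by the tartrate (the same facial rule that turns 2-methylprop-2-en-1-ol into (S)-2-methylglycidol), which should set 13S regardless of the remote decalin.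

Step 9
Reactants: 12 (13S)-13,16-epoxy alcohol
Product: 13 (13R)-13,16-epoxy-14-aldehyde (same spatial arrangement at C13; the descriptor changes by priority)
Conditions: [Cu(MeCN)4]OTf, 2,2'-bipyridine, TEMPO (5 mol % each), N-methylimidazole (10 mol %), air, MeCN, rt
Reagents that add atoms: none
Why: Copper/nitroxyl aerobic alcohol oxidation is sterically selective for the primary C14 alcohol over the hindered secondary 6β-OH and the tertiary 9-OH, and its mildly basic medium leaves the epoxide closed.

Step 10
Reactants: 13 (13R)-13,16-epoxy-14-aldehyde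
Product: 14 (13S)-13-ethynyl-13,16-epoxide (C14≡C15H)
Conditions: dimethyl (1-diazo-2-oxopropyl)phosphonate, K2CO3, MeOH, 0 °C to rt
Reagents that add atoms: dimethyl (1-diazo-2-oxopropyl)phosphonate, SMILES COP(=O)(OC)C(=[N+]=[N-])C(C)=O
Why: Ohira–Bestmann homologation brings in C15 through an alkylidene carbene and 1,2-hydrogen shift, and the aldehyde has no α-hydrogen, so C13 cannot epimerise.

Step 11
Reactants: 14 (13S)-13-ethynyl-13,16-epoxide
Product: 15 6β-acetate of 14
Conditions: Ac2O, Et3N, DMAP, CH2Cl2, rt
Reagents that add atoms: acetic anhydride, SMILES CC(=O)OC(C)=O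
Why: DMAP-catalysed acylation takes the secondary 6β-OH and leaves the hindered tertiary 9-OH free, and after this point no reagent that attacks esters is used.

Step 12
Reactants: 15 6β-acetoxy ethynyl epoxide
Product: 16 (13R)-ring C oxolane with C13 bearing ethynyl and C16H2OH
Conditions: camphorsulfonic acid (10 mol %), CH2Cl2, 0 °C; Et3N quench
Reagents that add atoms: none
Why: Acid-catalysed 5-exo-tet epoxide opening, in which O9 attacks the tertiary propargylic C13 from the rear of the C13–O bond, closes ring C with inversion (13S to 13R, C16 cis to C8) and frees the C16 hydroxyl.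

Step 13
Reactants: 16 (13R)-ring C oxolane alkynol
Product: 17 target, (5R,6R,8R,9R,10S,13R)-6β-acetoxy-9α,13;15,16-diepoxylabd-14-ene with 5β-H
Conditions: Mo(CO)6 (25 mol %), Et3N, Et2O, hν (350 nm), rt; chromatography on Et3N-deactivated silica
Reagents that add atoms: none
Why: Molybdenum-carbonyl-catalysed 5-endo cycloisomerisation of a but-3-yn-1-ol through a metal vinylidene joins the C16 oxygen to C15 and gives the C14=C15 enol ether of ring D in an amine-buffered medium, so the acid-labile spiro enol ether appears only in the last flask.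

Compound list
1 | 2,6-dimethyl-1,4-benzoquinone | CC1=CC(=O)C=C(C)C1=O | starting material
2 | 4-methylpenta-1,3-diene | C=CC=C(C)C | starting material
3 | (5R,10S)-cis-enedione, C2=C3 and C7=C8 alkenes | O=C1C=C(C)C(=O)[C@@]2(C)CC=CC(C)(C)[C@@H]12 | intermediate
4 | (5R,6S,10S)-6α-hydroxy enone | O[C@H]1C=C(C)C(=O)[C@@]2(C)CC=CC(C)(C)[C@@H]12 | intermediate
5 | (5R,6R,10S)-6β-(4-nitrobenzoyloxy) enone | O=C(O[C@@H]1C=C(C)C(=O)[C@@]2(C)CC=CC(C)(C)[C@@H]12)c1ccc(cc1)[N+](=O)[O-] | intermediate
6 | (5R,6R,10S)-6β-hydroxy enone | O[C@@H]1C=C(C)C(=O)[C@@]2(C)CC=CC(C)(C)[C@@H]12 | intermediate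
7 | (5R,6R,8R,10S)-6β-hydroxy-8α-methyl-9-ketone | O[C@@H]1C[C@@H](C)C(=O)[C@@]2(C)CCCC(C)(C)[C@@H]12 | intermediate
8 | (5R,6R,8R,9R,10S)-9β-vinyl-6β,9α-diol | O[C@@H]1C[C@@H](C)[C@](O)(C=C)[C@@]2(C)CCCC(C)(C)[C@@H]12 | intermediate
9 | 2-bromoprop-2-en-1-ol | C=C(Br)CO | starting material
10 | C12 9-BBN borane of 8 | O[C@@H]1C[C@@H](C)[C@](O)(CCB3C4CCCC3CCC4)[C@@]2(C)CCCC(C)(C)[C@@H]12 | intermediate
11 | (5R,6R,8R,9R,10S)-triol with 3-(hydroxymethyl)but-3-enyl chain on C9β | O[C@@H]1C[C@@H](C)[C@](O)(CCC(=C)CO)[C@@]2(C)CCCC(C)(C)[C@@H]12 | intermediate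
12 | (13S)-13,16-epoxy alcohol | O[C@@H]1C[C@@H](C)[C@](O)(CC[C@]3(CO)CO3)[C@@]2(C)CCCC(C)(C)[C@@H]12 | intermediate
13 | (13R)-13,16-epoxy-14-aldehyde | O[C@@H]1C[C@@H](C)[C@](O)(CC[C@]3(C=O)CO3)[C@@]2(C)CCCC(C)(C)[C@@H]12 | intermediate
14 | (13S)-13-ethynyl-13,16-epoxide | O[C@@H]1C[C@@H](C)[C@](O)(CC[C@]3(C#C)CO3)[C@@]2(C)CCCC(C)(C)[C@@H]12 | intermediate
15 | 6β-acetate of 14 | CC(=O)O[C@@H]1C[C@@H](C)[C@](O)(CC[C@]3(C#C)CO3)[C@@]2(C)CCCC(C)(C)[C@@H]12 | intermediate
16 | (13R)-ring C oxolane, C13 ethynyl and hydroxymethyl, 6β-acetate | CC(=O)O[C@@H]1C[C@@H](C)[C@]2(CC[C@@](C#C)(CO)O2)[C@@]2(C)CCCC(C)(C)[C@@H]12 | intermediate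
17 | CNP0242014.2 | CC(=O)O[C@@H]1C[C@@H](C)[C@]2(CC[C@]3(C=COC3)O2)[C@@]2(C)CCCC(C)(C)[C@@H]12 | target

Total step count: 13. Longest linear sequence: 13 (steps 1 to 13; every other component is purchased).

Steps most likely to fail

Step 1. The diene rarely adopts its s-cis form and is a good monomer for cationic oligomerisation. It may be consumed by the acidic catalyst before it cycloadds, or the reaction may stall. The fallback sets out from 1 and returns at 3, and makes the same two bonds with an activated diene.
- Mesityl oxide is silylated (TIPSOTf, Et3N) to 4-methyl-2-(triisopropylsilyloxy)penta-1,3-diene F1. This is a 2-silyloxydiene of the kind that is the standard partner of quinones with this catalyst family, and its oxygen reinforces attack of C1 on C10.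
- Cycloaddition with 1 under the conditions of step 1 gives the C2 silyl enol ether cycloadduct F2.
- CsF and PhNTf2 in DME convert it into the C2 enol triflate F3.
- Pd(OAc)2, PPh3, HCO2H and Bu3N in DMF replace the triflate by hydrogen and give 3.

Step 3. Activation of the concave, hindered 6α-hydroxyl may be slow. In the oxyphosphonium ion H5 stands anti to the leaving group, so loss of H5 towards a conjugated dienone may outrun substitution. The fallback sets out from 3 and returns at 6, replacing substitution by reagent-controlled reduction. It is a CBS reduction with (S)-2-methyl-CBS-oxazaborolidine and catecholborane in toluene at −78 °C. The branched C5 side acts as the large group and C7–H as the small group of the C6 ketone, so hydride is delivered to the α face against the substrate bias. This gives the 6β-alcohol directly in place of steps 2 to 4. No new compound arises on this path (F0).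

Step 8. The Lewis acidic titanium may let the 9-OH attack the fresh epoxide in the flask. Ring closure at this stage leaves C13 with two identical CH2OH arms and erases the stereochemical information; attack at C16 would build a six-membered ether instead. The fallback sets out from 11 and returns at 13, differentiating the two arms before the epoxide exists.
- MnO2 in CH2Cl2 oxidises only the allylic alcohol to the 2-substituted acrolein F4.
- Iminium-catalysed nucleophilic epoxidation with H2O2 and a diphenylprolinol silyl ether (antipode chosen for 13R) gives epoxy aldehyde 13, whose C13 is deactivated towards premature opening by the neighbouring formyl group.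

Further compounds
F1 | step 1 | 4-methyl-2-(triisopropylsilyloxy)penta-1,3-diene | C=C(O[Si](C(C)C)(C(C)C)C(C)C)C=C(C)C
F2 | step 1 | (5R,10S)-C2 silyl enol ether cycloadduct | O=C1C=C(C)C(=O)[C@@]2(C)CC(O[Si](C(C)C)(C(C)C)C(C)C)=CC(C)(C)[C@@H]12
F3 | step 1 | (5R,10S)-C2 enol triflate | O=C1C=C(C)C(=O)[C@@]2(C)CC(OS(=O)(=O)C(F)(F)F)=CC(C)(C)[C@@H]12
F0 | step 3 | none | none
F4 | step 8 | (5R,6R,8R,9R,10S)-6β,9α-diol with 3-formylbut-3-enyl chain on C9β | O[C@@H]1C[C@@H](C)[C@](O)(CCC(=C)C=O)[C@@]2(C)CCCC(C)(C)[C@@H]12
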